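**Retrosynthetic overview**
1. Target ⇐ (BCl3; twofold Rieche formylation) dimethyl ether 22 ⇐ inversion of the benzylic centre C9 (DDQ, then ionic hydrogenation), removal of the ring-D carbonyl (dithiolane, Raney nickel) and hydrogenation of an exocyclic methylene at C6' ⇐ spirodienone tetracycle 15.
2. Key disconnection of ring C (the cyclopentane) at its CH2–C(Me) bond (C1–C9a) and its O–CH–spiro bond (C3a–C3): 15 ⇐ 4H-chromene 8 (rings A and B) + 5-isopropyl-8-methylspiro[2.5]octa-4,7-dien-6-one 13 (ring D carrying a three-membered ring), joined by a Lewis-acid-catalysed, strain-release formal [3+2] cycloaddition.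
3. Enabling feature: the spiro carbon shared by rings C and D carries both CH2 groups of ring C and lies para to C4' in a six-membered ring with the substitution pattern of thymol, so C1–C2–C3 can be stored as the cyclopropane of a homo-quinone methide; the other two ring-C atoms, C9a and C3a, are the enol-ether carbons next to O4 of ring B.
4. Order of ring formation: ring A is bought (5,7-dimethoxycoumarin), ring B is shaped into the 4H-chromene (steps 1–5), ring D comes from thymol by dearomatisation (steps 6–8), and ring C with the spiro centre forms last, in the key step.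
5. Absolute configuration: a copper-catalysed asymmetric conjugate addition sets C9 as S; this centre steers the key step from the opposite face and is then inverted to R (step 14); the bromine atoms of 6–19 are temporary blocking groups.

Key step: step 9

Remark: tetracycles are numbered as spiro[cyclopenta[b]chromene-3,1'-cyclohexane] (C1 and C2 are CH2, C3 = C1' is the spiro carbon, C3a is O–CH, O4, C4a–C8a the arene, C9 the benzylic CH, C9a the angular C–Me; ring D is C1'–C6'), with rings A (arene), B (pyran), C (cyclopentane) and D (cyclohexene); the target SMILES is read as (3R,3aR,9R,9aS,6'R), with the isobutyl group cis to C1 and the 6'-methyl group syn to C3a.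

**Step 1**
Reactants: 1 5,7-dimethoxycoumarin; 2 isobutylmagnesium bromide
Product: 3 (4S)-4-isobutyl-5,7-dimethoxychroman-2-one
Conditions: 2 (1.2 equiv), CuBr·SMe2 (5 mol %), Josiphos-type ferrocenyl diphosphine (6 mol %, the enantiomer that gives 4S), t-BuOMe, −75 °C; NH4Cl (aq)
Reagents that add atoms: none
Why: Copper-catalysed asymmetric conjugate addition of a Grignard reagent to a coumarin, in which the chiral diphosphine–copper complex selects the enoate face and so sets C4 (4S), the centre that later steers the key step.

**Step 2**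
Reactants: 3 (4S)-4-isobutyl-5,7-dimethoxychroman-2-one
Product: 5 (3S,4S)-4-isobutyl-5,7-dimethoxy-3-methylchroman-2-one, via lithium enolate 4 (not isolated)
Conditions: LDA (1.1 equiv), THF, −78 °C; then MeI, −78 → −40 °C
Reagents that add atoms: iodomethane, CI
Why: Lactone enolate alkylation in which methyl iodide enters anti to the C4 isobutyl group (3,4-trans), at a centre that becomes sp2 again in step 5.

**Step 3**
Reactants: 5 (3S,4S)-4-isobutyl-5,7-dimethoxy-3-methylchroman-2-one
Product: 6 (3S,4S)-6,8-dibromo-4-isobutyl-5,7-dimethoxy-3-methylchroman-2-one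
Conditions: NBS (2.2 equiv), MeCN, 0 °C → rt
Reagents that add atoms: N-bromosuccinimide, O=C1CCC(=O)N1Br
Why: Electrophilic aromatic bromination of the two free positions of the trioxygenated ring, which blocks ring A against Friedel–Crafts alkylation in step 9.

**Step 4**
Reactants: 6 (3S,4S)-6,8-dibromo-4-isobutyl-5,7-dimethoxy-3-methylchroman-2-one
Product: 7 6,8-dibromo-4-isobutyl-5,7-dimethoxy-3-methylchroman-2-ol (lactol)
Conditions: DIBAL-H (1.1 equiv), CH2Cl2, −78 °C; Rochelle salt (aq)
Reagents that add atoms: none
Why: Partial reduction of the aryl lactone to the lactol at low temperature, which leaves C3 and C4 untouched and creates an anomeric centre of no consequence.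

**Step 5**
Reactants: 7 6,8-dibromo-4-isobutyl-5,7-dimethoxy-3-methylchroman-2-ol
Product: 8 (4S)-6,8-dibromo-4-isobutyl-5,7-dimethoxy-3-methyl-4H-chromene
Conditions: TsOH·H2O (5 mol %), PhMe, reflux, Dean–Stark trap
Reagents that add atoms: none
Why: Acid-catalysed dehydration of the 2-chromanol through its oxocarbenium ion gives the enol ether, and because only the C3 hydrogen can be lost the C4 stereocentre is retained.

**Step 6**
Reactants: 9 thymol; 10 chloroacetyl chloride
Product: 11 2-chloro-1-(4-hydroxy-5-isopropyl-2-methylphenyl)ethan-1-one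
Conditions: AlCl3 (2.5 equiv), CH2Cl2, 0 °C → rt; HCl (aq)
Reagents that add atoms: none
Why: Friedel–Crafts acylation in which the hydroxyl group directs the acylium ion to its para position, the site flanked only by the methyl group and a hydrogen.

**Step 7**
Reactants: 11 2-chloro-1-(4-hydroxy-5-isopropyl-2-methylphenyl)ethan-1-one
Product: 12 4-(2-chloroethyl)-2-isopropyl-5-methylphenol
Conditions: Et3SiH (2.5 equiv), TFA, rt
Reagents that add atoms: none
Why: Ionic hydrogenation of the para-hydroxyaryl ketone to the methylene group through the stabilised benzylic cation, with the primary chloride inert.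

**Step 8**
Reactants: 12 4-(2-chloroethyl)-2-isopropyl-5-methylphenol
Product: 13 5-isopropyl-8-methylspiro[2.5]octa-4,7-dien-6-one
Conditions: t-BuOK (1.0 equiv), t-BuOH/Et2O, 0 °C → rt; filtered through basic alumina and used at once as a solution
Reagents that add atoms: none
Why: Intramolecular para-C-alkylation of the phenoxide (Ar1-3 participation, 3-exo-tet) expels chloride and gives the dearomatised, achiral spirocyclopropyl dienone, as known for 4-(2-haloethyl)phenols.

**Step 9**
Reactants: 8 (4S)-6,8-dibromo-4-isobutyl-5,7-dimethoxy-3-methyl-4H-chromene; 13 5-isopropyl-8-methylspiro[2.5]octa-4,7-dien-6-one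
Product: 15 (9S)-dibromo spirodienone tetracycle, via oxocarbenium phenolate zwitterion 14 (not isolated)
Conditions: Sc(OTf)3 (10 mol %), 2,6-di-tert-butylpyridine (20 mol %), 4 Å MS, CH2Cl2, −40 → 0 °C, slow addition of 13 (1.3 equiv)
Reagents that add atoms: none
Why: Proposed new method: Sc(OTf)3 on the carbonyl oxygen turns the spirocyclopropane of 13 into a homo-quinone methide (incipient phenonium ion), and the nucleophilic enol-ether carbon C3 of 8 opens it at either of the two equivalent CH2 carbons, driven by release of the three-ring strain (about 27 kcal/mol) and aromatisation of ring D, to give the oxocarbenium phenolate 14; the phenolate then adds through its para carbon to the oxocarbenium carbon with renewed dearomatisation and release of the catalyst. The closest known reaction types are the Lewis-acid-catalysed formal [3+2] cycloaddition of donor–acceptor cyclopropanes with enol ethers, the ring opening of spiro[2.5]octa-4,7-dien-6-ones by nucleophiles, and ipso-Friedel–Crafts (Ar1-5) dearomative spirocyclisations of para-substituted phenols. Ring C is the only ring closed, by 5-exo-trig attack of the arene ipso carbon on the oxocarbenium carbon. C9a is set by attack on the chromene face anti to the pseudo-axial isobutyl group at C4 of 8 (the 4S centre from step 1), C3a follows because the two-carbon tether can only reach the same face (cis B/C fusion), and the spiro carbon is set by the rotamer of the phenolate ring in the closure, which should turn its ortho methyl group towards the substituent-free ring oxygen and away from the angular methyl group and H3a. The step needs chemoselectivity for the enol ether over the electron-rich arene and a cationic intermediate that cannot escape by proton loss; the first is secured by the bromine atoms on both free ring-A positions and the second by the quaternary C9a next to the oxocarbenium carbon.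

**Step 10**
Reactants: 15 (9S)-dibromo spirodienone tetracycle
Product: 17 (9S)-6'-methylene-4'-ketone, via lithium dienolate 16 (not isolated)
Conditions: LDA (1.2 equiv), THF, −78 °C; then AcOH, −78 °C
Reagents that add atoms: none
Why: The C6' methyl group is the only acidic position of the cross-conjugated dienone, so γ-deprotonation gives the extended enolate and kinetic α-protonation at C5' gives the deconjugated ketone with an exocyclic methylene group (deconjugative protonation).

**Step 11**
Reactants: 17 (9S)-6'-methylene-4'-ketone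
Product: 18 (9S,6'R)-6'-methyl enone
Conditions: H2 (1 atm), RhCl(PPh3)3 (5 mol %), PhH/EtOH, rt
Reagents that add atoms: none
Why: Homogeneous hydrogenation reduces the 1,1-disubstituted alkene and leaves the trisubstituted enone, and hydrogen is delivered to the ring-D face next to the C2 methylene group because the other face is covered by O4 and ring A, which places the 6'-methyl group syn to C3a.

**Step 12**
Reactants: 18 (9S,6'R)-6'-methyl enone
Product: 19 (9S)-4'-dithiolane
Conditions: HS(CH2)2SH (3 equiv), BF3·OEt2, CH2Cl2, 0 °C → rt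
Reagents that add atoms: ethane-1,2-dithiol, SCCS
Why: Lewis-acid-mediated dithioketalisation of the enone carbonyl, which proceeds without migration of the conjugated double bond as with cyclohexenone dithioketals.

**Step 13**
Reactants: 19 (9S)-4'-dithiolane
Product: 20 (9S)-6,8-dimethoxy tetracycle
Conditions: Raney nickel (W-2, excess), EtOH, reflux
Reagents that add atoms: none
Why: Reductive desulfurisation converts the dithiolane into a methylene group with the trisubstituted alkene left in place, and the same reagent hydrogenolyses both aryl–bromine bonds once the blocking groups have done their work.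

**Step 14**
Reactants: 20 (9S)-6,8-dimethoxy tetracycle
Product: 22 (9R)-6,8-dimethoxy tetracycle, via 9-alkylidene chroman 21 (not isolated)
Conditions: DDQ (1.05 equiv), CH2Cl2, 0 °C → rt; then Et3SiH (3 equiv), TFA (2 equiv), −40 °C
Reagents that add atoms: none
Why: DDQ removes the benzylic hydride at C9 (a 2,4,6-trioxygenated benzyl cation, as in the C4 oxidation of 5,7-dialkoxyflavans) and proton loss gives styrene 21, whose ionic hydrogenation should deliver hydride to the planar cation on the face anti to the pseudo-axial C1 methylene group, inverting C9 to R with the isobutyl group cis to ring C.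

**Step 15**
Reactants: 22 (9R)-6,8-dimethoxy tetracycle
Product: 23 6,8-dimethoxy-5,7-dicarbaldehyde
Conditions: Cl2CHOMe (6 equiv), TiCl4 (6 equiv), CH2Cl2, −78 → 0 °C; H2O
Reagents that add atoms: dichloromethyl methyl ether, COC(Cl)Cl; water, O
Why: Twofold Rieche formylation of the two free positions of the trialkoxybenzene ring, each of which is ortho or para to all three oxygen donors, so that the second formyl group can still enter.

**Step 16**
Reactants: 23 6,8-dimethoxy-5,7-dicarbaldehyde
Product: 24 CNP0121396.1 (target)
Conditions: BCl3 (4 equiv), CH2Cl2, −78 → 0 °C; H2O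
Reagents that add atoms: none
Why: Chelation-assisted cleavage of the two aryl methyl ethers, each ortho to a formyl group, should leave the chroman ether and the ring-D alkene untouched and give the target.

**Compound list**
1 | 5,7-dimethoxy-2H-chromen-2-one (5,7-dimethoxycoumarin) | COc1cc(OC)c2ccc(=O)oc2c1 | starting material
2 | isobutylmagnesium bromide | CC(C)C[Mg]Br | starting material
3 | (4S)-4-isobutyl-5,7-dimethoxychroman-2-one | CC(C)C[C@@H]1c2c(OC)cc(OC)cc2OC(=O)C1 | intermediate
4 | lithium enolate of 3 (lithium (4S)-4-isobutyl-5,7-dimethoxy-4H-chromen-2-olate) | CC(C)C[C@@H]1c2c(OC)cc(OC)cc2OC(O[Li])=C1 | intermediate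
5 | (3S,4S)-4-isobutyl-5,7-dimethoxy-3-methylchroman-2-one (3,4-trans) | CC(C)C[C@@H]1c2c(OC)cc(OC)cc2OC(=O)[C@H]1C | intermediate
6 | (3S,4S)-6,8-dibromo-4-isobutyl-5,7-dimethoxy-3-methylchroman-2-one | CC(C)C[C@@H]1c2c(OC)c(Br)c(OC)c(Br)c2OC(=O)[C@H]1C | intermediate
7 | (3S,4S)-6,8-dibromo-4-isobutyl-5,7-dimethoxy-3-methylchroman-2-ol (lactol, anomeric mixture expected, drawn as the 2S anomer) | CC(C)C[C@@H]1c2c(OC)c(Br)c(OC)c(Br)c2O[C@H](O)[C@H]1C | intermediate
8 | (4S)-6,8-dibromo-4-isobutyl-5,7-dimethoxy-3-methyl-4H-chromene | CC(C)C[C@@H]1c2c(OC)c(Br)c(OC)c(Br)c2OC=C1C | intermediate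
9 | thymol (2-isopropyl-5-methylphenol) | Cc1ccc(C(C)C)c(O)c1 | starting material
10 | chloroacetyl chloride | ClCC(Cl)=O | starting material
11 | 2-chloro-1-(4-hydroxy-5-isopropyl-2-methylphenyl)ethan-1-one | O=C(CCl)c1cc(C(C)C)c(O)cc1C | intermediate
12 | 4-(2-chloroethyl)-2-isopropyl-5-methylphenol | ClCCc1cc(C(C)C)c(O)cc1C | intermediate
13 | 5-isopropyl-8-methylspiro[2.5]octa-4,7-dien-6-one | O=C1C=C(C)C2(CC2)C=C1C(C)C | intermediate
14 | oxocarbenium phenolate zwitterion: (4R)-6,8-dibromo-4-isobutyl-5,7-dimethoxy-3-methyl-3-[2-(5-isopropyl-2-methyl-4-oxidophenyl)ethyl]-3,4-dihydrochromenylium, side chain trans to isobutyl (scandium-bound in the flask) | CC(C)C[C@@H]1c2c(OC)c(Br)c(OC)c(Br)c2[O+]=C[C@@]1(C)CCc1cc(C(C)C)c([O-])cc1C | intermediate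
15 | (9S)-5,7-dibromo-9-isobutyl-3'-isopropyl-6,8-dimethoxy-6',9a-dimethyl-1,2,3a,9-tetrahydro-9aH-spiro[cyclopenta[b]chromene-3,1'-cyclohexa[2,5]dien]-4'-one; C3, C3a and C9a arranged in space as in the target (C6' on the side of O4, B/C cis), isobutyl trans to C1 | CC(C)C[C@@H]1c2c(OC)c(Br)c(OC)c(Br)c2O[C@@H]2[C@@]1(C)CC[C@@]21C=C(C(C)C)C(=O)C=C1C | intermediate
16 | lithium dienolate of 15 (4'-lithiooxy-6'-methylenecyclohexa-2',4'-diene form of ring D) | CC(C)C[C@@H]1c2c(OC)c(Br)c(OC)c(Br)c2O[C@@H]2[C@@]1(C)CC[C@@]21C=C(C(C)C)C(O[Li])=CC1=C | intermediate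
17 | deconjugated isomer of 15: ring D is 3'-isopropyl-6'-methylenecyclohex-2'-en-4'-one (C5' is CH2), other centres as in 15 | CC(C)C[C@@H]1c2c(OC)c(Br)c(OC)c(Br)c2O[C@@H]2[C@@]1(C)CC[C@@]21C=C(C(C)C)C(=O)CC1=C | intermediate
18 | (9S,6'R)-enone: ring D is 3'-isopropyl-6'-methylcyclohex-2'-en-4'-one with the 6'-methyl group syn to C3a, other centres as in 15 | CC(C)C[C@@H]1c2c(OC)c(Br)c(OC)c(Br)c2O[C@@H]2[C@@]1(C)CC[C@@]21C=C(C(C)C)C(=O)C[C@H]1C | intermediate
19 | 4',4'-(ethane-1,2-diyldisulfanediyl) ketal (1,3-dithiolane) of 18 | CC(C)C[C@@H]1c2c(OC)c(Br)c(OC)c(Br)c2O[C@@H]2[C@@]1(C)CC[C@@]21C=C(C(C)C)C3(SCCS3)C[C@H]1C | intermediate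
20 | (3R,3aR,9S,9aS,6'R)-9-isobutyl-3'-isopropyl-6,8-dimethoxy-6',9a-dimethyl-1,2,3a,9-tetrahydro-9aH-spiro[cyclopenta[b]chromene-3,1'-cyclohex[2]ene] (9-epimer of 22) | CC(C)C[C@@H]1c2c(OC)cc(OC)cc2O[C@@H]2[C@@]1(C)CC[C@@]21C=C(C(C)C)CC[C@H]1C | intermediate
21 | 9-(2-methylpropylidene) analogue of 20 (drawn as the E isomer, geometry of no consequence) | CC(C)/C=C1/c2c(OC)cc(OC)cc2O[C@@H]2[C@@]1(C)CC[C@@]21C=C(C(C)C)CC[C@H]1C | intermediate
22 | (3R,3aR,9R,9aS,6'R)-9-isobutyl-3'-isopropyl-6,8-dimethoxy-6',9a-dimethyl-1,2,3a,9-tetrahydro-9aH-spiro[cyclopenta[b]chromene-3,1'-cyclohex[2]ene] | CC(C)C[C@H]1c2c(OC)cc(OC)cc2O[C@@H]2[C@@]1(C)CC[C@@]21C=C(C(C)C)CC[C@H]1C | intermediate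
23 | (3R,3aR,9R,9aS,6'R)-9-isobutyl-3'-isopropyl-6,8-dimethoxy-6',9a-dimethyl-1,2,3a,9-tetrahydro-9aH-spiro[cyclopenta[b]chromene-3,1'-cyclohex[2]ene]-5,7-dicarbaldehyde | CC(C)C[C@H]1c2c(OC)c(C=O)c(OC)c(C=O)c2O[C@@H]2[C@@]1(C)CC[C@@]21C=C(C(C)C)CC[C@H]1C | intermediate
24 | CNP0121396.1: (3R,3aR,9R,9aS,6'R)-6,8-dihydroxy-9-isobutyl-3'-isopropyl-6',9a-dimethyl-1,2,3a,9-tetrahydro-9aH-spiro[cyclopenta[b]chromene-3,1'-cyclohex[2]ene]-5,7-dicarbaldehyde | CC(C)C[C@H]1c2c(O)c(C=O)c(O)c(C=O)c2O[C@@H]2[C@@]1(C)CC[C@@]21C=C(C(C)C)CC[C@H]1C | target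

**Step count**
Total: 16 steps. Longest linear sequence: 13 steps (steps 1–5 and 9–16); the thymol branch (steps 6–8) joins at step 9.

**Steps most likely to fail**

1. Step 9 (key step, proposed new method). C–C bond formation by the fully substituted enol-ether carbon may be slower than Lewis-acid-induced self-condensation of 13, and the ring closure may show poor rotamer (facial) selectivity at the spiro carbon. Fallback: the two bonds are made one after the other by known reactions. Setting out from lactone 6, LDA (THF, −78 °C) gives the lithium lactone enolate F1, which opens the cyclopropane of 13 at a CH2 carbon (carbanion ring opening of a spiro[2.5]octadienone, an enolate alkylation anti to the C4 isobutyl group) to give the phenol lactone F2. DIBAL-H (CH2Cl2, −78 °C) reduces it to the lactol F3. BF3·OEt2 (CH2Cl2, −78 → −20 °C) then ionises the lactol, and the free phenol closes ring C by acid-mediated ipso-Friedel–Crafts dearomatisation, under conditions in which the spiro epimers can equilibrate through the reversible ring closure. The fallback comes back to the route at 15.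

2. Step 14. Hydride abstraction at the hindered benzylic C–H may be incomplete, and the acid of the ionic hydrogenation may reduce or shift the ring-D alkene. Fallback: the benzylic position is activated through the phenol oxidation level instead of by hydride abstraction. Setting out from 20, EtSNa (DMF, 140 °C) cleaves both methyl ethers to the 9-epi bisphenol F4. Ag2O (Et2O, rt) oxidises the para-alkylphenol to the para-quinone methide F5. NaBH4 (THF/MeOH, −20 °C) adds hydride to C9 in a 1,6-fashion, again from the face anti to C1, to give the (9R) bisphenol F6. Vilsmeier–Haack diformylation (POCl3, DMF, 0 °C → rt; NaOAc aq) then gives the target, so the fallback comes back to the route at 24 and steps 15 and 16 are not needed.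

3. Step 15. HCl may add to the ring-D alkene, or the alkene may rearrange through a cation under TiCl4/Cl2CHOMe, and the second formylation may stall. Fallback: the formyl groups are introduced through aryllithium chemistry without a Lewis acid. Setting out from 22, NBS (2.1 equiv, MeCN, −20 °C) brominates both arene positions to the dibromide F7. t-BuLi (4.2 equiv, THF, −78 °C) gives the dilithio arene F8 by twofold bromine–lithium exchange, and DMF then gives the dialdehyde. The fallback comes back to the route at 23.

**Further compounds**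
F1 | step 9 | lithium enolate of lactone 6 | CC(C)C[C@@H]1c2c(OC)c(Br)c(OC)c(Br)c2OC(O[Li])=C1C
F2 | step 9 | (4R)-6,8-dibromo-3-[2-(4-hydroxy-5-isopropyl-2-methylphenyl)ethyl]-4-isobutyl-5,7-dimethoxy-3-methylchroman-2-one, side chain trans to isobutyl | CC(C)C[C@@H]1c2c(OC)c(Br)c(OC)c(Br)c2OC(=O)[C@@]1(C)CCc1cc(C(C)C)c(O)cc1C
F3 | step 9 | lactol of F2 (chroman-2-ol, one anomer drawn) | CC(C)C[C@@H]1c2c(OC)c(Br)c(OC)c(Br)c2O[C@H](O)[C@@]1(C)CCc1cc(C(C)C)c(O)cc1C
F4 | step 14 | 6,8-diol (bisphenol) corresponding to 20, 9S | CC(C)C[C@@H]1c2c(O)cc(O)cc2O[C@@H]2[C@@]1(C)CC[C@@]21C=C(C(C)C)CC[C@H]1C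
F5 | step 14 | para-quinone methide of F4 (C9=C8a, C6=O, 8-hydroxy) | CC(C)CC1=C2C(O)=CC(=O)C=C2O[C@@H]2[C@@]1(C)CC[C@@]21C=C(C(C)C)CC[C@H]1C
F6 | step 14 | 6,8-diol (bisphenol) corresponding to 22, 9R | CC(C)C[C@H]1c2c(O)cc(O)cc2O[C@@H]2[C@@]1(C)CC[C@@]21C=C(C(C)C)CC[C@H]1C
F7 | step 15 | 5,7-dibromo derivative of 22 | CC(C)C[C@H]1c2c(OC)c(Br)c(OC)c(Br)c2O[C@@H]2[C@@]1(C)CC[C@@]21C=C(C(C)C)CC[C@H]1C
F8 | step 15 | 5,7-dilithio derivative of 22 | CC(C)C[C@H]1c2c(OC)c([Li])c(OC)c([Li])c2O[C@@H]2[C@@]1(C)CC[C@@]21C=C(C(C)C)CC[C@H]1C
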